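**Plan**

- Ring B (C1, C2, C3, C4, C4a, C8a) is cut at C8a–C1, C1–C2 and C3–C4. This gives a para-alkylphenyl(methoxy)carbene complex of chromium, one of its CO ligands and propyne (Dötz benzannulation, then oxidation to the quinone).
- The cut is possible because ring A carries its only substituent at C7, para to C4a, so the precursor is a para-disubstituted benzene with two equivalent ortho carbons. Ring B has Me at C2 and H at C3, the pattern a terminal alkyne delivers with Me next to the CO-derived C1.
- Side-chain cuts: C2'–C3' (B-alkyl Suzuki coupling of 4-bromostyrene with an (E)-vinyl iodide), C4'–Me (carboalumination of a terminal alkyne), C5'–C6' (alkylation of lithiated 1-(trimethylsilyl)propyne by epoxygeranyl triflate).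
- Forward order: geraniol → epoxide → enyne → anti-diol → acetonide → vinyl iodide → aryl bromide → carbene complex → ring B last; then acetonide off and C7' acetate on.
- Stereochemistry: C7' and C8' come from Sharpless epoxidation of geraniol (D-(−)-tartrate) and invertive hydrolysis at C8'. The C3'=C4' (E) geometry comes from syn-carboalumination and stereoretentive coupling.

Key step: step 8

Remark (numbering): ring atoms are numbered as in 2-methyl-1,4-naphthoquinone (C1=O next to C2–Me, side chain on C7); chain carbons run from C1' (benzylic) to C13'; geraniol C1–C3 become C6'–C8'.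

**Route**

Step 1
Reactants: 1 geraniol
Product: 2 (2R,3R)-2,3-epoxygeraniol
Conditions: t-BuOOH, Ti(OiPr)4 (5 mol%), D-(−)-diisopropyl tartrate (6 mol%), 4 Å MS, CH2Cl2, −20 °C
Reagents that add atoms: tert-butyl hydroperoxide, CC(C)(C)OO
Why: Sharpless asymmetric epoxidation, in which the allylic hydroxyl binds the titanium–tartrate catalyst so that only the C2=C3 alkene reacts, the D-(−)-tartrate directs oxygen to the face giving the (2R,3R)-epoxide (future C7' and, before inversion, C8'), and the E geometry fixes their relative configuration.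

Step 2
Reactants: 2 (2R,3R)-2,3-epoxygeraniol; 3 1-(trimethylsilyl)propyne
Product: 6 trimethyl{4-[(2R,3R)-3-methyl-3-(4-methylpent-3-en-1-yl)oxiran-2-yl]but-1-yn-1-yl}silane, via epoxy triflate 4 (not isolated), via lithiated silylpropyne 5 (not isolated)
Conditions: 2, n-BuLi, THF, −78 °C, then Tf2O, −78 °C; separately 3, n-BuLi, THF, −78 → −20 °C; combine at −78 °C, DMPU, −78 → −40 °C
Reagents that add atoms: none
Why: Alkylation of a propargylic organolithium by a primary triflate, where at −78 °C displacement at C1 should be far faster than opening of the trisubstituted epoxide without a Lewis acid, the silyl group steers the ambident anion to react at its CH2 terminus (alkyne, not allene), and no stereocentre is touched.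

Step 3
Reactants: 6 epoxy silyl enyne
Product: 8 (5R,6S)-6,10-dimethylundec-9-en-1-yne-5,6-diol, via silyl alkyne diol 7 (not isolated)
Conditions: HClO4 (aq., cat.), THF/H2O, 0 °C → rt; then K2CO3, MeOH, rt
Reagents that add atoms: water, O
Why: Acid-catalysed epoxide hydrolysis of the borderline A-2 type, in which water attacks the protonated epoxide at the tertiary carbon C8' from the face opposite the C–O bond, so C8' is inverted to S while the C7'–O bond (R) is untouched and the anti diol results; methanolysis with K2CO3 then frees the terminal alkyne.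

Step 4
Reactants: 8 (5R,6S)-6,10-dimethylundec-9-en-1-yne-5,6-diol
Product: 9 (4R,5S)-4-(but-3-yn-1-yl)-2,2,5-trimethyl-5-(4-methylpent-3-en-1-yl)-1,3-dioxolane
Conditions: 2,2-dimethoxypropane, PPTS (cat.), CH2Cl2, rt
Reagents that add atoms: 2,2-dimethoxypropane, COC(C)(C)OC
Why: Acid-catalysed transacetalization masks both hydroxyls as the isopropylidene acetal for the organoaluminium, organolithium and chromium steps without touching either stereocentre.

Step 5
Reactants: 9 acetonide alkyne
Product: 11 (4R,5S)-4-[(3E)-4-iodo-3-methylbut-3-en-1-yl]-2,2,5-trimethyl-5-(4-methylpent-3-en-1-yl)-1,3-dioxolane, via alkenylalane 10 (not isolated)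
Conditions: Me3Al, Cp2ZrCl2 (0.3 equiv), H2O (1 equiv), CH2Cl2, −20 °C; then I2, THF, −20 → 0 °C
Reagents that add atoms: trimethylaluminium, C[Al](C)C; iodine, II
Why: Negishi zirconium-catalysed methylalumination adds Me and Al syn across the terminal alkyne with Al on the terminal carbon, and iodinolysis with retention gives the (E)-vinyl iodide that fixes the C3'=C4' geometry; the water-accelerated low-temperature variant is chosen so that Me3Al does not cleave the acetonide.

Step 6
Reactants: 12 4-bromostyrene; 11 vinyl iodide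
Product: 14 1-bromo-4-{(3E)-4-methyl-6-[(4R,5S)-2,2,5-trimethyl-5-(4-methylpent-3-en-1-yl)-1,3-dioxolan-4-yl]hex-3-en-1-yl}benzene, via alkylborane 13 (not isolated)
Conditions: 12, 9-BBN, THF, 0 °C → rt; then 11, PdCl2(dppf) (5 mol%), AsPh3, Cs2CO3, DMF/THF/H2O, rt
Reagents that add atoms: none
Why: B-alkyl Suzuki–Miyaura coupling, in which 9-BBN hydroborates the styrene at its terminal carbon and the alkylborane couples with the vinyl iodide with retention of the E geometry; oxidative addition into the C(sp2)–I bond at room temperature should be much faster than into the electron-neutral aryl C–Br bond, which is kept for step 7.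

Step 7
Reactants: 14 aryl bromide; 15 hexacarbonylchromium, Cr(CO)6
Product: 18 pentacarbonyl{methoxy[4-((3E)-4-methyl-6-[(4R,5S)-2,2,5-trimethyl-5-(4-methylpent-3-en-1-yl)-1,3-dioxolan-4-yl]hex-3-en-1-yl)phenyl]methylidene}chromium, via aryllithium 16 (not isolated), via lithium acylchromate 17 (not isolated)
Conditions: n-BuLi, THF, −78 °C; Cr(CO)6, −78 °C → rt; then Me3OBF4, CH2Cl2, 0 °C
Reagents that add atoms: trimethyloxonium tetrafluoroborate, C[O+](C)C.F[B-](F)(F)F
Why: Fischer carbene synthesis, in which bromine–lithium exchange gives the aryllithium, this adds to a CO ligand of Cr(CO)6, and O-methylation of the acylchromate gives the aryl(methoxy)carbene complex; the acetonide and the trisubstituted alkenes are inert to these reagents at low temperature.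

Step 8
Reactants: 18 carbene complex; 19 propyne
Product: 22 2-methyl-7-{(3E)-4-methyl-6-[(4R,5S)-2,2,5-trimethyl-5-(4-methylpent-3-en-1-yl)-1,3-dioxolan-4-yl]hex-3-en-1-yl}naphthalene-1,4-dione, via chromium vinylketene complex 20 (not isolated), via methoxynaphthol 21 (not isolated)
Conditions: propyne (excess, THF solution), THF, 50 °C, sealed tube; then air, (NH4)2Ce(NO3)6, MeCN/H2O, 0 °C, 15 min
Reagents that add atoms: water, O
Why: Dötz benzannulation with oxidative work-up: loss of one CO from 18 lets propyne coordinate and insert into the Cr=C bond with its CH terminus bonded to the carbene carbon (the methyl-bearing carbon stays on chromium for steric reasons), and CO insertion then gives the chromium-bound vinylketene 20. A 6π electrocyclization of 20 onto an ortho carbon of the benzene ring forms the C8a–C1 bond and closes the six-membered ring B (ketene carbon to arene ortho carbon), and tautomerization gives naphthol 21 with OH at C1, Me at C2, H at C3 and OMe at C4. The closest known reaction type is the benzannulation of aryl(alkoxy)carbene complexes of chromium with terminal alkynes, which places the larger alkyne substituent next to the CO-derived carbon. No stereocentre is formed. The step needs regioselective alkyne insertion, secured by the H/Me size difference of propyne; it needs no choice between ortho positions because the para-substituted ring makes them equivalent, and the hindered trisubstituted side-chain alkenes should not compete with the alkyne. (NH4)2Ce(NO3)6 then removes chromium and oxidizes the 4-methoxy-1-naphthol to the 1,4-quinone with loss of methanol, and the short cold exposure should spare the acetonide.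

Step 9
Reactants: 22 quinone acetonide
Product: 23 7-[(3E,7R,8S)-7,8-dihydroxy-4,8,12-trimethyltrideca-3,11-dien-1-yl]-2-methylnaphthalene-1,4-dione
Conditions: AcOH/H2O (4:1), 40 °C
Reagents that add atoms: none
Why: Mild aqueous acid hydrolyses the isopropylidene acetal through the oxocarbenium ion at the acetal carbon, so neither the C7'–O nor the C8'–O bond is broken and both configurations are kept, while the quinone and the trisubstituted alkenes tolerate dilute acetic acid.

Step 10
Reactants: 23 quinone diol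
Product: 24 chabrolonaphthoquinone B
Conditions: Ac2O, pyridine, DMAP (cat.), CH2Cl2, 0 °C → rt
Reagents that add atoms: acetic anhydride, CC(=O)OC(C)=O
Why: DMAP-catalysed acylation should acetylate the secondary C7' hydroxyl with retention while the tertiary C8' hydroxyl does not react at room temperature.

**Compound list**

1 | geraniol, (2E)-3,7-dimethylocta-2,6-dien-1-ol | CC(C)=CCC/C(C)=C/CO | starting material
2 | (2R,3R)-2,3-epoxygeraniol, [(2R,3R)-3-methyl-3-(4-methylpent-3-en-1-yl)oxiran-2-yl]methanol | OC[C@H]1O[C@]1(C)CCC=C(C)C | intermediate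
3 | 1-(trimethylsilyl)propyne | CC#C[Si](C)(C)C | starting material
4 | [(2R,3R)-3-methyl-3-(4-methylpent-3-en-1-yl)oxiran-2-yl]methyl trifluoromethanesulfonate | O=S(=O)(OC[C@H]1O[C@]1(C)CCC=C(C)C)C(F)(F)F | intermediate
5 | 3-lithio-1-(trimethylsilyl)propyne | [Li]CC#C[Si](C)(C)C | intermediate
6 | trimethyl{4-[(2R,3R)-3-methyl-3-(4-methylpent-3-en-1-yl)oxiran-2-yl]but-1-yn-1-yl}silane | C[Si](C)(C)C#CCC[C@H]1O[C@]1(C)CCC=C(C)C | intermediate
7 | (5R,6S)-6,10-dimethyl-1-(trimethylsilyl)undec-9-en-1-yne-5,6-diol | C[Si](C)(C)C#CCC[C@@H](O)[C@@](C)(O)CCC=C(C)C | intermediate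
8 | (5R,6S)-6,10-dimethylundec-9-en-1-yne-5,6-diol | C#CCC[C@@H](O)[C@@](C)(O)CCC=C(C)C | intermediate
9 | (4R,5S)-4-(but-3-yn-1-yl)-2,2,5-trimethyl-5-(4-methylpent-3-en-1-yl)-1,3-dioxolane | C#CCC[C@H]1OC(C)(C)O[C@@]1(C)CCC=C(C)C | intermediate
10 | dimethyl{(1E)-2-methyl-4-[(4R,5S)-2,2,5-trimethyl-5-(4-methylpent-3-en-1-yl)-1,3-dioxolan-4-yl]but-1-en-1-yl}alumane | C[Al](C)/C=C(\C)CC[C@H]1OC(C)(C)O[C@@]1(C)CCC=C(C)C | intermediate
11 | (4R,5S)-4-[(3E)-4-iodo-3-methylbut-3-en-1-yl]-2,2,5-trimethyl-5-(4-methylpent-3-en-1-yl)-1,3-dioxolane | I/C=C(\C)CC[C@H]1OC(C)(C)O[C@@]1(C)CCC=C(C)C | intermediate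
12 | 4-bromostyrene | C=Cc1ccc(Br)cc1 | starting material
13 | 9-[2-(4-bromophenyl)ethyl]-9-borabicyclo[3.3.1]nonane | Brc1ccc(CCB2C3CCCC2CCC3)cc1 | intermediate
14 | 1-bromo-4-{(3E)-4-methyl-6-[(4R,5S)-2,2,5-trimethyl-5-(4-methylpent-3-en-1-yl)-1,3-dioxolan-4-yl]hex-3-en-1-yl}benzene | Brc1ccc(CC/C=C(\C)CC[C@H]2OC(C)(C)O[C@@]2(C)CCC=C(C)C)cc1 | intermediate
15 | hexacarbonylchromium, Cr(CO)6 | O=C=[Cr](=C=O)(=C=O)(=C=O)(=C=O)=C=O | starting material
16 | (4-{(3E)-4-methyl-6-[(4R,5S)-2,2,5-trimethyl-5-(4-methylpent-3-en-1-yl)-1,3-dioxolan-4-yl]hex-3-en-1-yl}phenyl)lithium | [Li]c1ccc(CC/C=C(\C)CC[C@H]2OC(C)(C)O[C@@]2(C)CCC=C(C)C)cc1 | intermediate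
17 | lithium pentacarbonyl{oxido[4-((3E)-4-methyl-6-[(4R,5S)-2,2,5-trimethyl-5-(4-methylpent-3-en-1-yl)-1,3-dioxolan-4-yl]hex-3-en-1-yl)phenyl]methylidene}chromate | [Li+].[O-]C(=[Cr](=C=O)(=C=O)(=C=O)(=C=O)=C=O)c1ccc(CC/C=C(\C)CC[C@H]2OC(C)(C)O[C@@]2(C)CCC=C(C)C)cc1 | intermediate
18 | pentacarbonyl{methoxy[4-((3E)-4-methyl-6-[(4R,5S)-2,2,5-trimethyl-5-(4-methylpent-3-en-1-yl)-1,3-dioxolan-4-yl]hex-3-en-1-yl)phenyl]methylidene}chromium | COC(=[Cr](=C=O)(=C=O)(=C=O)(=C=O)=C=O)c1ccc(CC/C=C(\C)CC[C@H]2OC(C)(C)O[C@@]2(C)CCC=C(C)C)cc1 | intermediate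
19 | propyne | CC#C | starting material
20 | tricarbonyl{(3E)-4-methoxy-2-methyl-4-[4-((3E)-4-methyl-6-[(4R,5S)-2,2,5-trimethyl-5-(4-methylpent-3-en-1-yl)-1,3-dioxolan-4-yl]hex-3-en-1-yl)phenyl]buta-1,3-dien-1-one}chromium | CO/C(c1ccc(CC/C=C(\C)CC[C@H]2OC(C)(C)O[C@@]2(C)CCC=C(C)C)cc1)=C/C(C)=C=O.O=C=[Cr](=C=O)=C=O | intermediate
21 | 4-methoxy-2-methyl-7-{(3E)-4-methyl-6-[(4R,5S)-2,2,5-trimethyl-5-(4-methylpent-3-en-1-yl)-1,3-dioxolan-4-yl]hex-3-en-1-yl}naphthalen-1-ol (formed as its tricarbonylchromium complex, freed by the oxidant) | COc1cc(C)c(O)c2cc(CC/C=C(\C)CC[C@H]3OC(C)(C)O[C@@]3(C)CCC=C(C)C)ccc12 | intermediate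
22 | 2-methyl-7-{(3E)-4-methyl-6-[(4R,5S)-2,2,5-trimethyl-5-(4-methylpent-3-en-1-yl)-1,3-dioxolan-4-yl]hex-3-en-1-yl}naphthalene-1,4-dione | CC1=CC(=O)c2ccc(CC/C=C(\C)CC[C@H]3OC(C)(C)O[C@@]3(C)CCC=C(C)C)cc2C1=O | intermediate
23 | 7-[(3E,7R,8S)-7,8-dihydroxy-4,8,12-trimethyltrideca-3,11-dien-1-yl]-2-methylnaphthalene-1,4-dione | CC1=CC(=O)c2ccc(CC/C=C(\C)CC[C@@H](O)[C@@](C)(O)CCC=C(C)C)cc2C1=O | intermediate
24 | chabrolonaphthoquinone B, (3E,7R,8S)-8-hydroxy-4,8,12-trimethyl-1-(7-methyl-5,8-dioxo-5,8-dihydronaphthalen-2-yl)trideca-3,11-dien-7-yl acetate | CC1=CC(=O)c2ccc(CC/C=C(\C)CC[C@@H](OC(C)=O)[C@@](C)(O)CCC=C(C)C)cc2C1=O | target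

**Step count and risks**

Total steps: 10. Longest linear sequence: 10 (geraniol 1 to target 24).

Steps most likely to fail:

1. Step 8 (benzannulation). The chromium intermediate may be diverted: alkyne insertion without the following CO insertion (cyclopentannulation), repeated alkyne insertion, erosion of the insertion regiochemistry with so small an alkyne, or thermal loss of the carbene ligand. The fallback closes the same C8a–C1 bond without chromium by the classical thermal ketene route; it sets out from 14 and returns at 22. Heck coupling of 14 with 2-methylbut-3-enoic acid (Pd(OAc)2, P(o-tol)3, Et3N, DMF, 90 °C) should give (3E)-2-methyl-4-arylbut-3-enoic acid F1. Ac2O/NaOAc at reflux converts F1 through the mixed anhydride and the vinylketene (alkene geometry equilibrating through the dienolate, then 6π closure onto the ring) into 2-methyl-1-naphthyl acetate F2. K2CO3/MeOH liberates naphthol F3, and (KSO3)2NO in buffered aqueous acetone oxidizes F3 at its free para position C4 to quinone 22.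

2. Step 3 (epoxide hydrolysis). The opening may run partly through an open tertiary cation, losing the invertive course at C8', or water may attack C7'; either erodes the configuration of the diol. The fallback sets both centres by SN2 events only; it sets out from 1 and returns at 7, replacing steps 1–3. Sharpless epoxidation of 1 with L-(+)-diisopropyl tartrate gives (2S,3S)-2,3-epoxygeraniol F4. PhSH/NaOH in t-BuOH/H2O at reflux effects Payne rearrangement (intramolecular inversion at the secondary carbon) with thiolate trapping of the terminal epoxide, giving the phenylthio diol F5. S-Methylation with Me3OBF4 gives the sulfonium salt F6, and aqueous NaOH closes it to (2S)-6-methyl-2-[(2R)-oxiran-2-yl]hept-5-en-2-ol F7. F7 is opened at its CH2 carbon by 5 (2.2 equiv, THF, −78 → 0 °C) to give 7, which then enters the K2CO3/MeOH stage of step 3.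

3. Step 6 (chemoselective coupling). Oxidative addition into the aryl C–Br bond may compete once the vinyl iodide is depleted, leading to oligomerization through the alkylborane, and slow transmetalation may allow protodeboronation. The fallback makes the C1'–C2' bond by a copper-catalysed sp3–sp3 coupling without palladium; it sets out from 9 and returns at 14. Alkenylalane 10, made as in step 5, is converted to the ate complex with n-BuLi and trapped with paraformaldehyde to give the (E)-allylic alcohol F8. CBr4/PPh3 gives the allylic bromide F9. Coupling of F9 with 4-bromobenzylmagnesium bromide and catalytic Li2CuCl4 (THF, −20 °C) at the unhindered primary carbon should give 14.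

Further compounds
F1 | step 8 | (3E)-2-methyl-4-(4-{(3E)-4-methyl-6-[(4R,5S)-2,2,5-trimethyl-5-(4-methylpent-3-en-1-yl)-1,3-dioxolan-4-yl]hex-3-en-1-yl}phenyl)but-3-enoic acid | OC(=O)C(C)/C=C/c1ccc(CC/C=C(\C)CC[C@H]2OC(C)(C)O[C@@]2(C)CCC=C(C)C)cc1
F2 | step 8 | 2-methyl-7-{(3E)-4-methyl-6-[(4R,5S)-2,2,5-trimethyl-5-(4-methylpent-3-en-1-yl)-1,3-dioxolan-4-yl]hex-3-en-1-yl}naphthalen-1-yl acetate | CC(=O)Oc1c(C)ccc2ccc(CC/C=C(\C)CC[C@H]3OC(C)(C)O[C@@]3(C)CCC=C(C)C)cc12
F3 | step 8 | 2-methyl-7-{(3E)-4-methyl-6-[(4R,5S)-2,2,5-trimethyl-5-(4-methylpent-3-en-1-yl)-1,3-dioxolan-4-yl]hex-3-en-1-yl}naphthalen-1-ol | Oc1c(C)ccc2ccc(CC/C=C(\C)CC[C@H]3OC(C)(C)O[C@@]3(C)CCC=C(C)C)cc12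
F4 | step 3 | (2S,3S)-2,3-epoxygeraniol | OC[C@@H]1O[C@@]1(C)CCC=C(C)C
F5 | step 3 | (2S,3S)-3,7-dimethyl-1-(phenylsulfanyl)oct-6-ene-2,3-diol | c1ccccc1SC[C@@H](O)[C@@](C)(O)CCC=C(C)C
F6 | step 3 | [(2S,3S)-2,3-dihydroxy-3,7-dimethyloct-6-en-1-yl](methyl)phenylsulfonium tetrafluoroborate | C[S+](c1ccccc1)C[C@@H](O)[C@@](C)(O)CCC=C(C)C.F[B-](F)(F)F
F7 | step 3 | (2S)-6-methyl-2-[(2R)-oxiran-2-yl]hept-5-en-2-ol | C1O[C@H]1[C@@](C)(O)CCC=C(C)C
F8 | step 6 | (2E)-3-methyl-5-[(4R,5S)-2,2,5-trimethyl-5-(4-methylpent-3-en-1-yl)-1,3-dioxolan-4-yl]pent-2-en-1-ol | OC/C=C(\C)CC[C@H]1OC(C)(C)O[C@@]1(C)CCC=C(C)C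
F9 | step 6 | (4R,5S)-4-[(3E)-5-bromo-3-methylpent-3-en-1-yl]-2,2,5-trimethyl-5-(4-methylpent-3-en-1-yl)-1,3-dioxolane | BrC/C=C(\C)CC[C@H]1OC(C)(C)O[C@@]1(C)CCC=C(C)C
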